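**Plan**

- Retrosynthesis: the target is cut at C12–C13 (alkylzinc/enol triflate coupling), then at C9–C11 ([3,3] shift from a C7 allylic alcohol, which also places the 7,8-alkene), then at C8–C9 (aldol condensation of a C7 ethyl ketone with the C9 aldehyde), then at C4–C18 (enolate methylation), and last at C1–C10 and C4–C5 together (Diels–Alder).
- Enabling feature: in ring A (C1–C5, C10) the quaternary C10 (CH3, C9) and C5 (H, C6) are neighbours with C9 and C6 trans, oxygen sits on C3 (para to C10) and the C19 carbon on C4 (next to C5). This is the imprint of an (E)-2-methyl enal (C10=C5, CHO = C9) on a 2-silyloxy-1-carbomethoxy diene (C1=C2–C3=C4).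
- Forward: ring A is closed first by the catalytic enantioselective Diels–Alder reaction, ring B second by aldol condensation, and the C9 chain is joined last (two carbons by Johnson–Claisen rearrangement, four by Negishi coupling).
- Stereochemistry: C10 and C5 come from the chiral oxazaborolidinium catalyst and the E enal; C4 from methylation anti to the C10 methyl; C9 from suprafacial transfer from the equatorial C7 alcohol; C3 from equatorial hydride attack; 13E from an E enol triflate.

Key step: step 5

Remarks before the steps: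
- The S catalyst is assigned from the usual binding model for α-substituted enals (formyl C–H···O contact, open Re face at C10); if the sense proved opposite, the R catalyst would be used.
- Methyl 3-oxopent-4-enoate is taken as purchased and silylated at once, because it oligomerises on storage.
- Atom labels in the explanations follow labdane numbering. Compounds 8–13 carry systematic names (naphthalene positions 1, 2, 4a, 5, 6, 7, 8, 8a = labdane C4, C3, C10, C9, C8, C7, C6, C5). Compounds 14–25 are named as ent-labdanes: each is the mirror image of the normal-series structure that the rest of the name describes, so C20, C19 and the C9 chain share one face and 5-H, C18 and the 3-oxygen the other.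

**Route**

Step 1
Reactants: 1 ethyl 3-oxopentanoate
Product: 2 ethyl 2-(2-ethyl-1,3-dioxolan-2-yl)acetate
Conditions: HOCH2CH2OH, p-toluenesulfonic acid monohydrate (cat.), benzene, reflux, Dean–Stark trap
Reagents that add atoms: ethane-1,2-diol, OCCO
Why: Acid-catalysed ketalisation with azeotropic removal of water protects the future C7 carbonyl and removes the acidity of the methylene that becomes C6.

Step 2
Reactants: 2 ethyl 2-(2-ethyl-1,3-dioxolan-2-yl)acetate
Product: 3 2-(2-ethyl-1,3-dioxolan-2-yl)acetaldehyde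
Conditions: i-Bu2AlH, CH2Cl2, −78 °C; aqueous potassium sodium tartrate (KNaC4H4O6)
Reagents that add atoms: none
Why: Partial reduction of the ester: at −78 °C the aluminium hemiacetal is stabilised by chelation to a dioxolane oxygen and releases the aldehyde only on work-up.

Step 3
Reactants: 3 2-(2-ethyl-1,3-dioxolan-2-yl)acetaldehyde; 4 2-(triphenylphosphoranylidene)propanal
Product: 5 (2E)-4-(2-ethyl-1,3-dioxolan-2-yl)-2-methylbut-2-enal
Conditions: toluene, 90 °C
Reagents that add atoms: none
Why: Wittig olefination with the formyl-stabilised ylide gives the E trisubstituted enal and stops after one olefination because the conjugated α-branched product is the poorer electrophile.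

Step 4
Reactants: 6 methyl 3-oxopent-4-enoate
Product: 7 methyl (2Z)-3-[(tert-butyldimethylsilyl)oxy]penta-2,4-dienoate
Conditions: t-BuMe2SiOTf, Et3N, Et2O, −78 → 0 °C
Reagents that add atoms: tert-butyldimethylsilyl trifluoromethanesulfonate, CC(C)(C)[Si](C)(C)OS(=O)(=O)C(F)(F)F
Why: O-Silylation of the hydrogen-bonded cis enol of the β-keto ester (silyl enol ether formation) should give the 2Z dienol ether, whose ester points away from the vinyl group so that the s-cis diene is accessible.

Step 5
Reactants: 5 (2E)-4-(2-ethyl-1,3-dioxolan-2-yl)-2-methylbut-2-enal; 7 methyl (2Z)-3-[(tert-butyldimethylsilyl)oxy]penta-2,4-dienoate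
Product: 8 methyl (1R,5R,6R)-2-[(tert-butyldimethylsilyl)oxy]-6-[(2-ethyl-1,3-dioxolan-2-yl)methyl]-5-formyl-5-methylcyclohex-2-ene-1-carboxylate
Conditions: (S)-3,3-diphenyl-1-(2-methylphenyl)tetrahydro-1H,3H-pyrrolo[1,2-c][1,3,2]oxazaborole (20 mol %), Tf2NH (18 mol %), CH2Cl2, −78 → −40 °C
Reagents that add atoms: none
Why: The boron of the oxazaborolidinium ion binds the formyl oxygen of 5 while the formyl C–H contacts the ring oxygen, which holds the s-trans enal over one phenyl group and leaves the Re face of C10 open; the diene adds to this face in a concerted but asynchronous [4+2] cycloaddition in which its silyloxy-activated terminus (C4) bonds to the enal β-carbon (C5) ahead of C1–C10. The closest known reaction type is the oxazaborolidinium-catalysed Diels–Alder reaction of α-substituted enals with 2-silyloxy dienes. Ring A closes as a cyclohexene silyl enol ether by intermolecular [4+2] cycloaddition, suprafacial on both partners. C10 and C5 are set together by the catalyst-controlled enal face, their relative configuration (C9 trans to C6) by the E alkene, and C4 by the endo position of the formyl group with the Z diene, a centre that is erased again in steps 6 and 7. The step needs regioselectivity, which the silyloxy group secures by making the ester-bearing terminus the nucleophilic one (C3–O para to C10), and π-facial selectivity, which the catalyst secures; a slight excess of oxazaborolidine over Tf2NH keeps free acid away from the ketal and the silyl enol ether.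

Step 6
Reactants: 8 methyl (1R,5R,6R)-2-[(tert-butyldimethylsilyl)oxy]-6-[(2-ethyl-1,3-dioxolan-2-yl)methyl]-5-formyl-5-methylcyclohex-2-ene-1-carboxylate
Product: 10 methyl (1R,4aR,8aR)-4a,6-dimethyl-2,7-dioxo-1,2,3,4,4a,7,8,8a-octahydronaphthalene-1-carboxylate, via keto aldehyde 9 (not isolated)
Conditions: 1 M HCl, THF, 25 °C; then p-toluenesulfonic acid monohydrate (cat.), benzene, reflux, Dean–Stark trap
Reagents that add atoms: water, O
Why: Hydrolysis frees the C3 and C7 ketones, and the acid-catalysed intramolecular aldol condensation (6-enolendo-exo-trig) of the ethyl ketone enol (C8) with the non-enolisable C9 aldehyde closes ring B irreversibly as the conjugated enone, the trans ring fusion being already fixed at C5 and C10 and C4 staying epimerisable.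

Step 7
Reactants: 10 methyl (1R,4aR,8aR)-4a,6-dimethyl-2,7-dioxo-1,2,3,4,4a,7,8,8a-octahydronaphthalene-1-carboxylate
Product: 11 methyl (1S,4aS,8aS)-1,4a,6-trimethyl-2,7-dioxo-1,2,3,4,4a,7,8,8a-octahydronaphthalene-1-carboxylate
Conditions: MeI, K2CO3, acetone, reflux
Reagents that add atoms: iodomethane, CI
Why: C-Alkylation of the β-keto ester enolate (the only position acidic enough for K2CO3) should occur on the face opposite the axial C10 methyl, as is usual for 3-oxo-4-alkoxycarbonyl enolates of trans-fused 10-methyl decalins, so the new methyl is equatorial (C18) and the ester axial and cis to C20 (C19).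

Step 8
Reactants: 11 methyl (1S,4aS,8aS)-1,4a,6-trimethyl-2,7-dioxo-1,2,3,4,4a,7,8,8a-octahydronaphthalene-1-carboxylate
Product: 12 methyl (1S,4aS,7R,8aS)-7-hydroxy-1,4a,6-trimethyl-2-oxo-1,2,3,4,4a,7,8,8a-octahydronaphthalene-1-carboxylate
Conditions: NaBH4, CeCl3·7H2O, MeOH, −78 °C
Reagents that add atoms: none
Why: Luche reduction: the hard borohydride adds 1,2 to the enone by axial attack and gives the pseudo-equatorial C7 alcohol cis to C20, while the non-conjugated C3 ketone, shielded by the quaternary C4, is expected to react more slowly.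

Step 9
Reactants: 12 methyl (1S,4aS,7R,8aS)-7-hydroxy-1,4a,6-trimethyl-2-oxo-1,2,3,4,4a,7,8,8a-octahydronaphthalene-1-carboxylate
Product: 14 12-ethyl 19-methyl ent-3-oxo-13,14,15,16-tetranorlabd-7-ene-12,19-dioate, via ketene acetal 13 (not isolated)
Conditions: CH3C(OEt)3, EtCO2H (cat.), 140 °C, distillation of EtOH
Reagents that add atoms: triethyl orthoacetate, CCOC(C)(OCC)OCC
Why: Johnson–Claisen rearrangement: the ketene acetal rearranges by a suprafacial [3,3] shift, so the CH2CO2Et group arrives at C9 on the face that carried the C7 oxygen (cis to C20) and the double bond moves to C7=C8.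

Step 10
Reactants: 14 12-ethyl 19-methyl ent-3-oxo-13,14,15,16-tetranorlabd-7-ene-12,19-dioate
Product: 16 ent-13,14,15,16-tetranorlabd-7-ene-3α,12,19-triol, via hydroxy diester 15 (not isolated)
Conditions: LiBH(s-Bu)3, THF, −78 °C; then LiAlH4, −78 → 25 °C
Reagents that add atoms: none
Why: Ketone reduction by the bulky trialkylborohydride takes place from the equatorial direction and gives the axial C3 alcohol (trans to C20, anti to the axial ester), after which LiAlH4 reduces both esters to the primary alcohols.

Step 11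
Reactants: 16 ent-13,14,15,16-tetranorlabd-7-ene-3α,12,19-triol
Product: 17 ent-12-iodo-13,14,15,16-tetranorlabd-7-ene-3α,19-diol
Conditions: I2, PPh3, imidazole, CH2Cl2, 0 °C
Reagents that add atoms: iodine, II
Why: Appel-type iodination runs through SN2 displacement of an alkoxyphosphonium ion, which is fast only at the unhindered C12 carbinol and not at the neopentyl C19 or the hindered secondary C3 hydroxyl.

Step 12
Reactants: 17 ent-12-iodo-13,14,15,16-tetranorlabd-7-ene-3α,19-diol
Product: 18 ent-3α-hydroxy-12-iodo-13,14,15,16-tetranorlabd-7-en-19-al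
Conditions: TEMPO (2,2,6,6-tetramethylpiperidin-1-oxyl, cat.), PhI(OAc)2, CH2Cl2, 25 °C
Reagents that add atoms: none
Why: Oxoammonium-mediated oxidation distinguishes the primary C19 alcohol from the secondary C3 alcohol and stops at the aldehyde, which cannot enolise because C4 is quaternary.

Step 13
Reactants: 18 ent-3α-hydroxy-12-iodo-13,14,15,16-tetranorlabd-7-en-19-al
Product: 19 ent-3α-acetoxy-12-iodo-13,14,15,16-tetranorlabd-7-en-19-al
Conditions: Ac2O, Et3N, 4-(dimethylamino)pyridine (cat.), CH2Cl2, 0 °C
Reagents that add atoms: acetic anhydride, CC(=O)OC(C)=O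
Why: Nucleophile-catalysed acylation esterifies the hindered axial C3 alcohol with retention, and the short reaction at 0 °C without pyridine as solvent avoids N-alkylation by the primary iodide.

Step 14
Reactants: 20 tert-butyl 3-oxobutanoate
Product: 21 tert-butyl (2E)-3-{[(trifluoromethyl)sulfonyl]oxy}but-2-enoate
Conditions: (CF3SO2)2O, aqueous Me4NOH, hexanes, 5 → 25 °C
Reagents that add atoms: trifluoromethanesulfonic anhydride, O=S(=O)(OS(=O)(=O)C(F)(F)F)C(F)(F)F
Why: O-Sulfonylation of the non-chelated ammonium enolate in the two-phase medium is expected to give the E enol triflate (triflate trans to the ester), whereas a chelated lithium enolate would give the Z isomer.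

Step 15
Reactants: 19 ent-3α-acetoxy-12-iodo-13,14,15,16-tetranorlabd-7-en-19-al; 21 tert-butyl (2E)-3-{[(trifluoromethyl)sulfonyl]oxy}but-2-enoate
Product: 23 tert-butyl ent-3α-acetoxy-19-oxolabda-7,13E-dien-15-oate, via alkylzinc iodide 22 (not isolated)
Conditions: Zn dust (activated with BrCH2CH2Br and Me3SiCl), LiCl, THF, 40 °C; then 21, Pd(PPh3)4 (5 mol %), 25 → 50 °C
Reagents that add atoms: none
Why: Zinc inserts into the primary C–I bond without touching the acetate or the hindered non-enolisable aldehyde, and the palladium-catalysed Negishi coupling with the enol triflate proceeds with retention of alkene geometry to give the 13E enoate.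

Step 16
Reactants: 23 tert-butyl ent-3α-acetoxy-19-oxolabda-7,13E-dien-15-oate
Product: 25 ent-3α-acetoxy-19-oxolabda-7,13E-dien-15-oic acid, via trimethylsilyl ester 24 (not isolated)
Conditions: Me3SiOTf, 2,6-lutidine, CH2Cl2, 0 °C; then aqueous citric acid
Reagents that add atoms: none
Why: Silyl triflate-mediated cleavage of the tert-butyl ester (loss of isobutene) works without protic acid, so the acetate, the aldehyde and the trisubstituted alkene stay untouched, and the silyl ester is hydrolysed on work-up.

**Compound list**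

1 | ethyl 3-oxopentanoate | CCC(=O)CC(=O)OCC | starting material
2 | ethyl 2-(2-ethyl-1,3-dioxolan-2-yl)acetate | CCOC(=O)CC1(CC)OCCO1 | intermediate
3 | 2-(2-ethyl-1,3-dioxolan-2-yl)acetaldehyde | O=CCC1(CC)OCCO1 | intermediate
4 | 2-(triphenylphosphoranylidene)propanal | CC(C=O)=P(c1ccccc1)(c1ccccc1)c1ccccc1 | starting material
5 | (2E)-4-(2-ethyl-1,3-dioxolan-2-yl)-2-methylbut-2-enal | O=C/C(C)=C/CC1(CC)OCCO1 | intermediate
6 | methyl 3-oxopent-4-enoate | C=CC(=O)CC(=O)OC | starting material
7 | methyl (2Z)-3-[(tert-butyldimethylsilyl)oxy]penta-2,4-dienoate | C=C/C(O[Si](C)(C)C(C)(C)C)=C/C(=O)OC | intermediate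
8 | methyl (1R,5R,6R)-2-[(tert-butyldimethylsilyl)oxy]-6-[(2-ethyl-1,3-dioxolan-2-yl)methyl]-5-formyl-5-methylcyclohex-2-ene-1-carboxylate | C1(O[Si](C)(C)C(C)(C)C)=CC[C@@](C)(C=O)[C@H](CC2(CC)OCCO2)[C@H]1C(=O)OC | intermediate
9 | methyl (1R,5R,6R)-5-formyl-5-methyl-2-oxo-6-(2-oxobutyl)cyclohexane-1-carboxylate | O=C1CC[C@@](C)(C=O)[C@H](CC(=O)CC)[C@H]1C(=O)OC | intermediate
10 | methyl (1R,4aR,8aR)-4a,6-dimethyl-2,7-dioxo-1,2,3,4,4a,7,8,8a-octahydronaphthalene-1-carboxylate (keto form; C1 epimerisable) | O=C1CC[C@@]2(C)C=C(C)C(=O)C[C@@H]2[C@H]1C(=O)OC | intermediate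
11 | methyl (1S,4aS,8aS)-1,4a,6-trimethyl-2,7-dioxo-1,2,3,4,4a,7,8,8a-octahydronaphthalene-1-carboxylate | O=C1CC[C@@]2(C)C=C(C)C(=O)C[C@@H]2[C@]1(C)C(=O)OC | intermediate
12 | methyl (1S,4aS,7R,8aS)-7-hydroxy-1,4a,6-trimethyl-2-oxo-1,2,3,4,4a,7,8,8a-octahydronaphthalene-1-carboxylate | O=C1CC[C@@]2(C)C=C(C)[C@H](O)C[C@@H]2[C@]1(C)C(=O)OC | intermediate
13 | methyl (1S,4aS,7R,8aS)-7-[(1-ethoxyethenyl)oxy]-1,4a,6-trimethyl-2-oxo-1,2,3,4,4a,7,8,8a-octahydronaphthalene-1-carboxylate | O=C1CC[C@@]2(C)C=C(C)[C@H](OC(=C)OCC)C[C@@H]2[C@]1(C)C(=O)OC | intermediate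
14 | 12-ethyl 19-methyl ent-3-oxo-13,14,15,16-tetranorlabd-7-ene-12,19-dioate | O=C1CC[C@@]2(C)[C@H](CC(=O)OCC)C(C)=CC[C@@H]2[C@]1(C)C(=O)OC | intermediate
15 | 12-ethyl 19-methyl ent-3α-hydroxy-13,14,15,16-tetranorlabd-7-ene-12,19-dioate | O[C@H]1CC[C@@]2(C)[C@H](CC(=O)OCC)C(C)=CC[C@@H]2[C@]1(C)C(=O)OC | intermediate
16 | ent-13,14,15,16-tetranorlabd-7-ene-3α,12,19-triol | O[C@H]1CC[C@@]2(C)[C@H](CCO)C(C)=CC[C@@H]2[C@]1(C)CO | intermediate
17 | ent-12-iodo-13,14,15,16-tetranorlabd-7-ene-3α,19-diol | O[C@H]1CC[C@@]2(C)[C@H](CCI)C(C)=CC[C@@H]2[C@]1(C)CO | intermediate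
18 | ent-3α-hydroxy-12-iodo-13,14,15,16-tetranorlabd-7-en-19-al | O[C@H]1CC[C@@]2(C)[C@H](CCI)C(C)=CC[C@@H]2[C@]1(C)C=O | intermediate
19 | ent-3α-acetoxy-12-iodo-13,14,15,16-tetranorlabd-7-en-19-al | CC(=O)O[C@H]1CC[C@@]2(C)[C@H](CCI)C(C)=CC[C@@H]2[C@]1(C)C=O | intermediate
20 | tert-butyl 3-oxobutanoate | CC(=O)CC(=O)OC(C)(C)C | starting material
21 | tert-butyl (2E)-3-{[(trifluoromethyl)sulfonyl]oxy}but-2-enoate | C/C(OS(=O)(=O)C(F)(F)F)=C\C(=O)OC(C)(C)C | intermediate
22 | (ent-3α-acetoxy-19-oxo-13,14,15,16-tetranorlabd-7-en-12-yl)zinc iodide | CC(=O)O[C@H]1CC[C@@]2(C)[C@H](CC[Zn]I)C(C)=CC[C@@H]2[C@]1(C)C=O | intermediate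
23 | tert-butyl ent-3α-acetoxy-19-oxolabda-7,13E-dien-15-oate | CC(=O)O[C@H]1CC[C@@]2(C)[C@H](CC/C(C)=C/C(=O)OC(C)(C)C)C(C)=CC[C@@H]2[C@]1(C)C=O | intermediate
24 | trimethylsilyl ent-3α-acetoxy-19-oxolabda-7,13E-dien-15-oate | CC(=O)O[C@H]1CC[C@@]2(C)[C@H](CC/C(C)=C/C(=O)O[Si](C)(C)C)C(C)=CC[C@@H]2[C@]1(C)C=O | intermediate
25 | ent-3α-acetoxy-19-oxolabda-7,13E-dien-15-oic acid, (3S,4S,5S,9R,10S) in labdane numbering (CNP0312710.1) | CC(=O)O[C@H]1CC[C@@]2(C)[C@H](CC/C(C)=C/C(=O)O)C(C)=CC[C@@H]2[C@]1(C)C=O | target

**Count**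

Total step count: 16. Longest linear sequence: 14 steps (steps 1–3, 5–13, 15 and 16, from 1 to 25); steps 4 and 14 prepare the diene and the enol triflate.

**Steps most likely to fail**

Step 5. The cycloaddition may stall because the trisubstituted enal is a slow dienophile and the ester-bearing diene only a modest nucleophile, the diene may lose its silyl group to the Lewis acid, or the facial selectivity may be eroded. The fallback sets out from 5 and 6 and returns at 10; it forms the same two bonds stepwise under amine catalysis. Keto ester 6 serves directly as the four-carbon partner. A cinchona-derived primary amine salt (9-amino-9-deoxy-epi-quinine with CF3CO2H, or its quinidine-derived pseudo-enantiomer, whichever leads to the 5R,6R series) forms the iminium ion of 5. The doubly activated carbon of 6 adds to C5 (Michael addition), and the enamine so formed closes C10 onto the vinyl ketone (second Michael addition). Hydrolysis should give methyl (1R,5R,6R)-6-[(2-ethyl-1,3-dioxolan-2-yl)methyl]-5-formyl-5-methyl-2-oxocyclohexane-1-carboxylate F1, and the conditions of step 6 then convert it into 10.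

Step 9. Under the hot, acidic conditions of the orthoester rearrangement the allylic alcohol may ionise (elimination to a diene, scrambling at C7) faster than the congested ketene acetal rearranges. The fallback sets out from 12 and returns at 16; it uses the Eschenmoser–Claisen rearrangement under neutral conditions and a different reduction. Heating 12 with CH3C(OMe)2NMe2 in xylene at 140 °C should give, by the same suprafacial shift, methyl ent-12-(dimethylamino)-3,12-dioxo-13,14,15,16-tetranorlabd-7-en-19-oate F5. LiBH(s-Bu)3 at −78 °C then reduces the C3 ketone to methyl ent-12-(dimethylamino)-3α-hydroxy-12-oxo-13,14,15,16-tetranorlabd-7-en-19-oate F6. LiBHEt3, which takes tertiary amides to primary alcohols with loss of the amine and also reduces the ester, gives triol 16.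

Step 8. The borohydride may also reduce the C3 ketone (loss of chemoselectivity), which would give the unwanted equatorial C3 alcohol. The fallback sets out from 10 and returns at 14; it masks the C3 carbonyl before the reduction and introduces the C4 methyl group afterwards. Keto ester 10 with i-Pr3SiOTf and Et3N should give methyl (4aS,8aS)-4a,6-dimethyl-7-oxo-2-{[tri(propan-2-yl)silyl]oxy}-3,4,4a,7,8,8a-hexahydronaphthalene-1-carboxylate F2. Luche reduction, now with a single ketone present, gives methyl (4aS,7R,8aS)-7-hydroxy-4a,6-dimethyl-2-{[tri(propan-2-yl)silyl]oxy}-3,4,4a,7,8,8a-hexahydronaphthalene-1-carboxylate F3. Johnson–Claisen rearrangement as in step 9 gives methyl (4aS,5R,8aS)-5-(2-ethoxy-2-oxoethyl)-4a,6-dimethyl-2-{[tri(propan-2-yl)silyl]oxy}-3,4,4a,5,8,8a-hexahydronaphthalene-1-carboxylate F4. Bu4NF and MeI in THF then release the enolate and methylate C4 anti to C20, which gives 14.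

**Further compounds**

F1 | step 5 | methyl (1R,5R,6R)-6-[(2-ethyl-1,3-dioxolan-2-yl)methyl]-5-formyl-5-methyl-2-oxocyclohexane-1-carboxylate | O=C1CC[C@@](C)(C=O)[C@H](CC2(CC)OCCO2)[C@H]1C(=O)OC
F2 | step 8 | methyl (4aS,8aS)-4a,6-dimethyl-7-oxo-2-{[tri(propan-2-yl)silyl]oxy}-3,4,4a,7,8,8a-hexahydronaphthalene-1-carboxylate | C1(O[Si](C(C)C)(C(C)C)C(C)C)CC[C@@]2(C)C=C(C)C(=O)C[C@@H]2C=1C(=O)OC
F3 | step 8 | methyl (4aS,7R,8aS)-7-hydroxy-4a,6-dimethyl-2-{[tri(propan-2-yl)silyl]oxy}-3,4,4a,7,8,8a-hexahydronaphthalene-1-carboxylate | C1(O[Si](C(C)C)(C(C)C)C(C)C)CC[C@@]2(C)C=C(C)[C@H](O)C[C@@H]2C=1C(=O)OC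
F4 | step 8 | methyl (4aS,5R,8aS)-5-(2-ethoxy-2-oxoethyl)-4a,6-dimethyl-2-{[tri(propan-2-yl)silyl]oxy}-3,4,4a,5,8,8a-hexahydronaphthalene-1-carboxylate | C1(O[Si](C(C)C)(C(C)C)C(C)C)CC[C@@]2(C)[C@H](CC(=O)OCC)C(C)=CC[C@@H]2C=1C(=O)OC
F5 | step 9 | methyl ent-12-(dimethylamino)-3,12-dioxo-13,14,15,16-tetranorlabd-7-en-19-oate | O=C1CC[C@@]2(C)[C@H](CC(=O)N(C)C)C(C)=CC[C@@H]2[C@]1(C)C(=O)OC
F6 | step 9 | methyl ent-12-(dimethylamino)-3α-hydroxy-12-oxo-13,14,15,16-tetranorlabd-7-en-19-oate | O[C@H]1CC[C@@]2(C)[C@H](CC(=O)N(C)C)C(C)=CC[C@@H]2[C@]1(C)C(=O)OC
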